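## Structural features

The target is a 3,3''-linked biflavanone. A liquiritigenin unit (unit A, 7,4'-dihydroxyflavanone) and a naringenin unit (unit B, 5,7,4'-trihydroxyflavanone) are joined by one single bond between C3A and C3B. Each unit is a benzo-fused dihydropyran-4-one with a 4-hydroxyphenyl group at C2, so four contiguous stereocentres, C2A–C3A–C3B–C2B, run across the inter-unit bond. The configuration is (2S,3R) in both units, that is 2,3-trans in each pyranone ring. C3A and C3B are each alpha to one ketone and beta to the other (a 1,4-diketone), so both are epimerisable, and the diketone can cyclodehydrate under strong acid. Both pyranone rings can open by loss of the ring aryloxide from the C3 enolate (retro-oxa-Michael), and with a free 4'-hydroxyl also through a para-quinone methide, either of which would scramble C2A or C2B. The real difficulty is the crowded C3A–C3B bond between two secondary ring carbons and the control of four stereocentres without loss of the C2 centres. The key step uses the fact that C3B is the beta carbon of the unit A ketone (through C3A) and is also bonded to the carbonyl carbon C4B, which sits on the phloroglucinol ring ortho to O1B. A ketyl at C4B, tethered through C4aB, C8aB, O1B and C2B, can therefore add to C3B of an exocyclic C3A=C3B enone and close the pyran ring of unit B.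

## Logic of the disconnections

23 to 22. The five phenolic O–CH2OMe bonds are cut first. Free phenols would open the heterocycles through phenoxide and quinone-methide pathways and would quench bases and one-electron reductants. The gain is that every earlier intermediate is a neutral ether of one single kind. The demand is a final acidic step mild enough to leave C2A, C3A, C3B and C2B alone.

22 to 21. No skeletal bond is cut; the C3A–H bond is exchanged for its epimer. The trans,trans array of 22 is the thermodynamic one, so C3A need not be fixed kinetically in the C–C bond-forming step. The forward step must enolise C3A without expelling the ring aryloxides, so that C2A and C2B survive.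

21 to 20. The C4B=O double bond is taken back to a C4B–OH single bond. C4B is to be introduced as a nucleophilic ketyl carbon and therefore arrives at the alcohol oxidation level. Nothing is gained in size, but the retron for a reductive cyclisation appears. The forward oxidation must be neutral, because 21 is an epimerisable 1,4-diketone.

20 to 17 (key disconnection). The C3B–C4B ring bond and the C3A–H bond are cut. This opens the pyran ring of unit B, turns the inter-unit bond into a C3A=C3B alkene and leaves an aryl aldehyde. The crowded sp3–sp3 bond therefore never has to be made between two molecules, and three stereocentres (C3A, C3B, C4B) are traded for one alkene. The forward step demands polarity reversal of the formyl carbon by one-electron reduction, a 6-exo closure onto the enone beta carbon under control of C2B, and survival of the allylic C2B–O1B bond under reducing conditions.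

17 to 15 to 6 and 13. The C3A=C3B bond is cut in two stages: the pi bond by retro-dehydration to 15, the sigma bond by retro-aldol to 6 and 13. This divides the molecule into two halves of similar size, each with one stereocentre of independent origin (C2A in 6, C2B in 13). The forward C–C formation must use a preformed enolate at low temperature, because equilibrating condensation conditions would open the pyranone of 6 and racemise the alpha centre of 13. It must also choose the aliphatic formyl group of 13 over the aryl one.

13 to 12 to 11. No C–C bond is cut; both formyl groups of 13 are traced back through 12 to 11. An ester cannot be reduced to an aldehyde beside a free aryl aldehyde, so both carbonyls are taken down together and brought up together. The price is one redox step; the gain is that no chemoselectivity is asked for and that 12 is a configurationally robust resting point. The oxidation must not enolise the new alpha-aryloxy aldehyde.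

11 to 10 and 8. The C2B–O1B ether bond is cut. This separates the C2B stereocentre (chiral pool) from the phloroglucinol ring, and each piece is one step from a commercial compound. The forward substitution at a benzylic, ester-bearing carbon must be a clean SN2 inversion, which fixes the (S) alcohol 10 for the (R) ether 11, and it must tolerate the formyl group of 8.

10 to 9, and 8 to 7. Only O–CH2OMe bonds are cut. The demand is site selection: in 9 the carboxyl and phenol but not the secondary alcohol, in 7 two hydroxyls but not the one hydrogen-bonded to the formyl group.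

6 to 5 to 2 and 3. 6 is one enantiomer of 5, so a resolution is required. In 5 the O1A–C2A and C2A–C3A bonds are cut (retro-oxa-Michael, then retro-aldol condensation through 4) to give 2 and 3. The gain is two achiral aromatic building blocks; the demand is a resolution that leaves the ketone of the wanted enantiomer untouched.

2 to 1. One O–CH2OMe bond is cut; the forward step must alkylate only the hydroxyl para to the acetyl group.

## Other disconnections considered

Alternative 1: The cut is the C4aB–C5B bond of the phloroglucinol ring of unit B, which is unfolded to a polyketide chain stored as the 4-hydroxy-2-pyranone A2. Forward, Mg(OMe)2 in methanol opens the pyranone of A2 and the chain closes by Claisen condensation of the C4aB methylene onto the ester carbonyl. This gives the acylphloroglucinol A1, in which the pyranone of unit B is still open. C2B of A1 carries a silyl ether of configuration opposite to that of 23, so a later O1B–C2B closure with inversion is implied.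
- In favour: C4B is at the ketone oxidation level throughout, so no late oxidation is needed; on this point the alternative is better than the chosen plan. The symmetrical phloroglucinol makes the later ring closure regiochemically unambiguous, and no reductant ever meets the benzylic C2B–O bond.
- Against: the key step uses methoxide on a substrate with a beta-silyloxy ketone (C2B–O is beta to C4B, set up for E1cB loss), two epimerisable centres alpha to ketones and the base-labile pyranone of unit A. The chain may also fold by the competing aldol mode. A2 itself needs C3A, C3B and C2B to be set by acyclic stereocontrol and a polyanion acylation beside the unit A ketone.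
- Comparison: structurally it builds a ring that is commercial (as 7) and leaves the C3A–C3B bond and three stereocentres to an open chain, whereas the chosen plan lets C2B and a ring transition state control C3B. Mechanistically it is polar and strongly basic, where the chosen plan is reductive at low temperature. After A1 it needs desilylation, ring closure and deprotection, equal in number to the chosen end game, but the way to A2 is expected to be longer.

Alternative 2: The cuts are the two heterocyclic bonds O1A–C2A and O1B–C2B, leading back to the open 2,3-bis(4-hydroxybenzyl)-1,4-diaryl-1,4-diketone A4. Forward, DDQ oxidises both 4-hydroxybenzyl groups of A4 at the benzylic carbons to the quinone-methide level, and each ortho-phenol adds to its electrophilic carbon, closing both pyranones at once to give A3.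
- In favour: two rings and two stereocentres (C2A, C2B) in one operation, only C3A and C3B to be set beforehand, few protecting groups. On step economy it is potentially better than the chosen plan. Like the chosen plan it relies on the thermodynamic trans preference of each ring, so the two are equal on that point.
- Against: DDQ also attacks free electron-rich resorcinol and phloroglucinol rings and dehydrogenates flavanones to flavones. At the quinone-methide stage the C3 hydrogen, alpha to the ketone, can shift to give an alpha-benzylidene ketone, which would erase the C3 centres that carry all the stereochemical information. A4 is an unsymmetrical 2,3-disubstituted 1,4-diketone and needs an enantio- and diastereoselective hetero-coupling of two different ketone enolates, harder than the aldol union of 6 and 13.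
- Comparison: the chosen plan takes C2A and C2B from resolved or chiral-pool sources and corrects only C3; the alternative fixes C3 and derives C2 from it. The logic is mirrored, but the alternative's stereochemical source is the more fragile one, and its key step is an oxidation of a polyphenol against a chelation-directed reduction of a fully protected substrate.

Alternative 3: The cuts are C8A–C8aA and C4aA–C5A, which remove the benzo ring of unit A and reduce it to the monocyclic 5-bromo-2,3-dihydropyran-4-one A6 that already carries unit B at C3A. Forward, the diene A7, (E)-1-methoxy-3-(trimethylsilyloxy)buta-1,3-diene, adds across C4aA=C8aA of A6 with its CH2 terminus at the beta carbon C8aA. Loss of methanol and HBr then aromatises the new ring to give A5 with a free O7A hydroxyl.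
- In favour: the regiochemistry is electronically matched, the O7A phenol appears unprotected and differentiated, and the key step neither creates nor touches a stereocentre. On that point it is safer than the chosen key step, which creates three.
- Against: the ring that is built is the simplest part of the target and is commercial in 1. The dienophile is an electron-rich, alpha-substituted vinylogous ester, so forcing thermal or Lewis-acid conditions are to be expected for a cycloaddition that must create a quaternary C4aA; these threaten the acetals and the C3 centres. HBr loss needs base on a beta-aryloxy ketone. The C3A–C3B bond and all four stereocentres remain to be made on the way to A6, on a dihydropyranone that opens more easily than a flavanone.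
- Comparison: structurally it solves none of the central problems. Mechanistically it is a pericyclic step of low risk to stereochemistry but doubtful rate. In step economy it is clearly behind, because the construction of A6 replaces one commercial acetophenone.

Key step: step 11

Assumption: 3 and single-enantiomer 9 are purchased; the atom labels of the two flavanone units (suffix A, suffix B) are used for all intermediates, also before the rings exist.

Remark on stereochemistry: 20 is formulated with C3A cis to the C2A aryl group, the arrangement expected from kinetic protonation, with the skeleton unchanged; the trans arrangement is installed in step 13, where any trans epimer formed directly also ends up as 22.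

## Steps

Step 1
Reactants: 1 2,4-dihydroxyacetophenone
Product: 2 1-[2-hydroxy-4-(methoxymethoxy)phenyl]ethan-1-one
Conditions: MOMCl (1.1 equiv), K2CO3, acetone, 0 °C → rt
Reagents that add atoms: chloromethyl methyl ether (COCCl)
Why: O-alkylation of a phenoxide; the 2-hydroxyl is held in a hydrogen bond to the acetyl group and is much less nucleophilic, so only the 4-hydroxyl reacts.

Step 2
Reactants: 2 1-[2-hydroxy-4-(methoxymethoxy)phenyl]ethan-1-one; 3 4-(methoxymethoxy)benzaldehyde
Product: 5 rac-7-(methoxymethoxy)-2-[4-(methoxymethoxy)phenyl]-2,3-dihydro-4H-chromen-4-one, via chalcone 4 (not isolated)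
Conditions: KOH, EtOH, rt; then AcOH (to buffer as KOAc), reflux
Reagents that add atoms: none
Why: Claisen–Schmidt aldol condensation gives the (E)-chalcone 4 as its phenoxide; in the acetate buffer the phenol adds to the enone (intramolecular oxa-Michael, 6-endo-trig) to give the racemic flavanone. Chalcone left at equilibrium is separated and recycled.

Step 3
Reactants: 5 rac-7-(methoxymethoxy)-2-[4-(methoxymethoxy)phenyl]-2,3-dihydro-4H-chromen-4-one
Product: 6 (2S)-7-(methoxymethoxy)-2-[4-(methoxymethoxy)phenyl]-2,3-dihydro-4H-chromen-4-one
Conditions: RuCl[(R,R)-TsDPEN](p-cymene) (1 mol %), HCO2H/Et3N (5:2), EtOAc, rt, run slightly beyond half conversion; chromatography; chiral HPLC check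
Reagents that add atoms: none
Why: Kinetic resolution by asymmetric transfer hydrogenation. The (R,R) complex delivers hydride to give (4R) benzylic alcohols, and only in the (2R) ketone does this coincide with the favoured axial attack anti to the equatorial aryl group. The (2R) enantiomer is therefore consumed as the cis-(2R,4R)-flavan-4-ol and the (2S) ketone 6 is recovered.

Step 4
Reactants: 7 2,4,6-trihydroxybenzaldehyde
Product: 8 2-hydroxy-4,6-bis(methoxymethoxy)benzaldehyde
Conditions: MOMCl (2.1 equiv), i-Pr2NEt, CH2Cl2, 0 °C
Reagents that add atoms: chloromethyl methyl ether (COCCl)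
Why: O-alkylation; with two equivalents the hydroxyl hydrogen-bonded to the formyl group stays free, which leaves exactly the phenol that becomes O1B.

Step 5
Reactants: 9 (2S)-2-hydroxy-2-(4-hydroxyphenyl)acetic acid
Product: 10 methoxymethyl (2S)-2-hydroxy-2-[4-(methoxymethoxy)phenyl]acetate
Conditions: MOMCl (2.1 equiv), K2CO3, DMF, 0 °C → rt
Reagents that add atoms: chloromethyl methyl ether (COCCl)
Why: Carbonate generates only the carboxylate and the phenoxide, so these two are alkylated and the secondary alcohol stays free; the stereocentre is not involved. The methoxymethyl ester serves later as a reducible ester, which saves a separate esterification.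

Step 6
Reactants: 10 methoxymethyl (2S)-2-hydroxy-2-[4-(methoxymethoxy)phenyl]acetate; 8 2-hydroxy-4,6-bis(methoxymethoxy)benzaldehyde
Product: 11 methoxymethyl (2R)-2-[2-formyl-3,5-bis(methoxymethoxy)phenoxy]-2-[4-(methoxymethoxy)phenyl]acetate
Conditions: PPh3, diisopropyl azodicarboxylate, THF, 0 °C → rt
Reagents that add atoms: none
Why: Mitsunobu etherification: the alkoxyphosphonium ion of the alpha-hydroxy ester is displaced by the acidic, formyl-activated phenol in an SN2 process with inversion, so (S) becomes (R) at the future C2B. The adjacent ester carbonyl disfavours ionisation.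

Step 7
Reactants: 11 methoxymethyl (2R)-2-[2-formyl-3,5-bis(methoxymethoxy)phenoxy]-2-[4-(methoxymethoxy)phenyl]acetate
Product: 12 (2R)-2-[2-(hydroxymethyl)-3,5-bis(methoxymethoxy)phenoxy]-2-[4-(methoxymethoxy)phenyl]ethan-1-ol
Conditions: LiBH4 (3 equiv), THF, 0 °C → rt; aq NH4Cl
Reagents that add atoms: none
Why: LiBH4 reduces the aryl aldehyde and the activated alpha-aryloxy ester to primary alcohols and leaves acetals and aryl ethers alone. Reducing both carbonyls avoids an ester-over-aldehyde selection, and the stereocentre of 12 no longer bears an acidic hydrogen.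

Step 8
Reactants: 12 (2R)-2-[2-(hydroxymethyl)-3,5-bis(methoxymethoxy)phenoxy]-2-[4-(methoxymethoxy)phenyl]ethan-1-ol
Product: 13 (2R)-2-[2-formyl-3,5-bis(methoxymethoxy)phenoxy]-2-[4-(methoxymethoxy)phenyl]acetaldehyde
Conditions: Dess–Martin periodinane (3 equiv), NaHCO3, CH2Cl2, 0 °C → rt; aq Na2S2O3/NaHCO3; used at once without chromatography
Reagents that add atoms: none
Why: Buffered hypervalent iodine oxidation turns both primary alcohols into aldehydes under neutral, non-enolising conditions. The alpha-aryloxy aldehyde is configurationally labile, so it is carried on immediately.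

Step 9
Reactants: 6 (2S)-7-(methoxymethoxy)-2-[4-(methoxymethoxy)phenyl]-2,3-dihydro-4H-chromen-4-one; 13 (2R)-2-[2-formyl-3,5-bis(methoxymethoxy)phenoxy]-2-[4-(methoxymethoxy)phenyl]acetaldehyde
Product: 15 (2S)-3-{(2R)-2-[2-formyl-3,5-bis(methoxymethoxy)phenoxy]-1-hydroxy-2-[4-(methoxymethoxy)phenyl]ethyl}-7-(methoxymethoxy)-2-[4-(methoxymethoxy)phenyl]-2,3-dihydro-4H-chromen-4-one, via lithium enolate 14 (not isolated)
Conditions: 6 (1.2 equiv), LiN(i-Pr)2 (1.15 equiv), THF, −78 °C; then 13 in THF, −78 °C, short contact; AcOH, −78 °C
Reagents that add atoms: none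
Why: Directed aldol addition: the kinetic lithium enolate 14 is formed and used at −78 °C, where expulsion of the ring aryloxide (ring opening, loss of C2A) is slow. It adds to the aliphatic alpha-aryloxy aldehyde far faster than to the aryl aldehyde, which is deactivated by three donor oxygens and two ortho substituents. 15 is a mixture of epimers at C3A and the carbinol carbon, both of which are removed in step 10.

Step 10
Reactants: 15 (2S)-3-{(2R)-2-[2-formyl-3,5-bis(methoxymethoxy)phenoxy]-1-hydroxy-2-[4-(methoxymethoxy)phenyl]ethyl}-7-(methoxymethoxy)-2-[4-(methoxymethoxy)phenyl]-2,3-dihydro-4H-chromen-4-one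
Product: 17 (2R,3E)-3-{(2S)-2-[2-formyl-3,5-bis(methoxymethoxy)phenoxy]-2-[4-(methoxymethoxy)phenyl]ethylidene}-7-(methoxymethoxy)-2-[4-(methoxymethoxy)phenyl]-2,3-dihydro-4H-chromen-4-one, via methanesulfonate 16 (not isolated)
Conditions: MsCl, Et3N, CH2Cl2, 0 °C → rt
Reagents that add atoms: none
Why: Mesylation and in situ E1cB elimination through the C3A enolate; mesylate leaves far more readily than the ring aryloxide O1A, and the conjugated (E)-alkylidene ketone (C3B–H syn to the carbonyl) is the thermodynamically preferred isomer. A tertiary amine at or below room temperature is used to avoid deprotonation at the gamma position C2B. The descriptor at C2A changes to R only because the alkylidene carbon now outranks the aryl group; the spatial arrangement is that of 6.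

Step 11
Reactants: 17 (2R,3E)-3-{(2S)-2-[2-formyl-3,5-bis(methoxymethoxy)phenoxy]-2-[4-(methoxymethoxy)phenyl]ethylidene}-7-(methoxymethoxy)-2-[4-(methoxymethoxy)phenyl]-2,3-dihydro-4H-chromen-4-one
Product: 20 (2S,3S)-3-[(2S,3S,4S)-4-hydroxy-5,7-bis(methoxymethoxy)-2-[4-(methoxymethoxy)phenyl]-3,4-dihydro-2H-chromen-3-yl]-7-(methoxymethoxy)-2-[4-(methoxymethoxy)phenyl]-2,3-dihydro-4H-chromen-4-one, via SmI2-bound ketyl 18 (not isolated), via bis-SmI2 enolate alkoxide 19 (not isolated)
Conditions: SmI2 (0.1 M in THF, 2.2 equiv, slow addition), t-BuOH (3 equiv), THF (0.01 M), −78 °C; sat. aq NH4Cl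
Reagents that add atoms: none
Why: Divalent samarium, held by the formyl oxygen and the flanking O1B and O5B ether oxygens, transfers one electron to the aldehyde to give ketyl 18, whose nucleophilic carbon radical adds to the electrophilic beta carbon C3B of the enone and forms C3B–C4B. The alpha-keto radical at C3A takes a second electron to give the trivalent samarium enolate 19, which tert-butanol protonates at C3A. The closest known reaction type is the SmI2 ketyl–olefin (aldehyde–enone) reductive cyclisation of 2-(allyloxy)benzaldehyde-type substrates to 3-substituted chroman-4-ols. The pyran ring of unit B closes 6-exo-trig (ring atoms C4B, C4aB, C8aB, O1B, C2B, C3B; C3A stays outside). C3B is controlled by C2B: in the chair-like transition state the C2B aryl group is equatorial and the alkene branch takes the neighbouring equatorial site, so C3A ends up trans to that aryl group. At C4B the O–Sm group lies anti to the C3B branch, giving the 3,4-trans alcohol, a centre removed in step 12. At C3A, protonation anti to the pseudo-axial C2A aryl group should give the 2,3-cis arrangement drawn for 20, which is corrected in step 13. The step needs cyclisation to outrun two-electron cleavage of the gamma-aryloxy enone, pinacol coupling and reduction of the product ketone; chelation-directed reduction at the aldehyde, the short tether, slow addition of the reductant at −78 °C, high dilution and the absence of HMPA are meant to secure this.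

Step 12
Reactants: 20 (2S,3S)-3-[(2S,3S,4S)-4-hydroxy-5,7-bis(methoxymethoxy)-2-[4-(methoxymethoxy)phenyl]-3,4-dihydro-2H-chromen-3-yl]-7-(methoxymethoxy)-2-[4-(methoxymethoxy)phenyl]-2,3-dihydro-4H-chromen-4-one
Product: 21 (2S,3S)-3-[(2S,3R)-5,7-bis(methoxymethoxy)-2-[4-(methoxymethoxy)phenyl]-4-oxo-3,4-dihydro-2H-chromen-3-yl]-7-(methoxymethoxy)-2-[4-(methoxymethoxy)phenyl]-2,3-dihydro-4H-chromen-4-one
Conditions: Dess–Martin periodinane (1.5 equiv), NaHCO3, CH2Cl2, 0 °C → rt
Reagents that add atoms: none
Why: Hypervalent iodine oxidation of the secondary benzylic alcohol to the aryl ketone under buffered neutral conditions, so the new 1,4-diketone is not exposed to base. Any lactol between O4B–H and C4A=O is in equilibrium with the open hydroxy ketone and is drained through it.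

Step 13
Reactants: 21 (2S,3S)-3-[(2S,3R)-5,7-bis(methoxymethoxy)-2-[4-(methoxymethoxy)phenyl]-4-oxo-3,4-dihydro-2H-chromen-3-yl]-7-(methoxymethoxy)-2-[4-(methoxymethoxy)phenyl]-2,3-dihydro-4H-chromen-4-one
Product: 22 (2S,3R)-3-[(2S,3R)-5,7-bis(methoxymethoxy)-2-[4-(methoxymethoxy)phenyl]-4-oxo-3,4-dihydro-2H-chromen-3-yl]-7-(methoxymethoxy)-2-[4-(methoxymethoxy)phenyl]-2,3-dihydro-4H-chromen-4-one
Conditions: DBU (0.2 equiv), CH2Cl2, 0 °C → rt, followed by HPLC
Reagents that add atoms: none
Why: Thermodynamic epimerisation through the C3A (and C3B) enolates. Reprotonation of an enolate is much faster than expulsion of the ring aryloxide, so C2A and C2B keep their configuration while each C3 substituent settles trans (diequatorial) to the neighbouring aryl group, giving (2S,3R) in both units.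

Step 14
Reactants: 22 (2S,3R)-3-[(2S,3R)-5,7-bis(methoxymethoxy)-2-[4-(methoxymethoxy)phenyl]-4-oxo-3,4-dihydro-2H-chromen-3-yl]-7-(methoxymethoxy)-2-[4-(methoxymethoxy)phenyl]-2,3-dihydro-4H-chromen-4-one
Product: 23 (2S,3R)-3-[(2S,3R)-5,7-dihydroxy-2-(4-hydroxyphenyl)-4-oxo-3,4-dihydro-2H-chromen-3-yl]-7-hydroxy-2-(4-hydroxyphenyl)-2,3-dihydro-4H-chromen-4-one
Conditions: 3 M aq HCl, MeOH/THF, 45 °C
Reagents that add atoms: none
Why: Acid-catalysed acetal cleavage (transfer of the CH2OMe groups to methanol) frees the five phenols. Acid does not open the pyranone rings or disturb the already thermodynamic trans,trans array, and the moderate temperature avoids cyclodehydration of the 1,4-diketone.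

## Compound list

1 | 2,4-dihydroxyacetophenone | CC(=O)c1ccc(O)cc1O | starting material
2 | 1-[2-hydroxy-4-(methoxymethoxy)phenyl]ethan-1-one | CC(=O)c1ccc(OCOC)cc1O | intermediate
3 | 4-(methoxymethoxy)benzaldehyde | O=Cc1ccc(OCOC)cc1 | starting material
4 | (E)-1-[2-hydroxy-4-(methoxymethoxy)phenyl]-3-[4-(methoxymethoxy)phenyl]prop-2-en-1-one (chalcone, not isolated) | O=C(/C=C/c1ccc(OCOC)cc1)c1ccc(OCOC)cc1O | intermediate
5 | rac-7-(methoxymethoxy)-2-[4-(methoxymethoxy)phenyl]-2,3-dihydro-4H-chromen-4-one | O=C1CC(c2ccc(OCOC)cc2)Oc2cc(OCOC)ccc12 | intermediate
6 | (2S)-7-(methoxymethoxy)-2-[4-(methoxymethoxy)phenyl]-2,3-dihydro-4H-chromen-4-one | O=C1c2ccc(OCOC)cc2O[C@H](c2ccc(OCOC)cc2)C1 | intermediate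
7 | 2,4,6-trihydroxybenzaldehyde | O=Cc1c(O)cc(O)cc1O | starting material
8 | 2-hydroxy-4,6-bis(methoxymethoxy)benzaldehyde | O=Cc1c(O)cc(OCOC)cc1OCOC | intermediate
9 | (2S)-2-hydroxy-2-(4-hydroxyphenyl)acetic acid, (S)-4-hydroxymandelic acid | OC(=O)[C@@H](O)c1ccc(O)cc1 | starting material
10 | methoxymethyl (2S)-2-hydroxy-2-[4-(methoxymethoxy)phenyl]acetate | COCOC(=O)[C@@H](O)c1ccc(OCOC)cc1 | intermediate
11 | methoxymethyl (2R)-2-[2-formyl-3,5-bis(methoxymethoxy)phenoxy]-2-[4-(methoxymethoxy)phenyl]acetate | COCOC(=O)[C@H](Oc1cc(OCOC)cc(OCOC)c1C=O)c1ccc(OCOC)cc1 | intermediate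
12 | (2R)-2-[2-(hydroxymethyl)-3,5-bis(methoxymethoxy)phenoxy]-2-[4-(methoxymethoxy)phenyl]ethan-1-ol | OC[C@H](Oc1cc(OCOC)cc(OCOC)c1CO)c1ccc(OCOC)cc1 | intermediate
13 | (2R)-2-[2-formyl-3,5-bis(methoxymethoxy)phenoxy]-2-[4-(methoxymethoxy)phenyl]acetaldehyde | O=C[C@H](Oc1cc(OCOC)cc(OCOC)c1C=O)c1ccc(OCOC)cc1 | intermediate
14 | lithium (2S)-7-(methoxymethoxy)-2-[4-(methoxymethoxy)phenyl]-2H-chromen-4-olate (lithium enolate of 6, not isolated) | [Li]OC=1c2ccc(OCOC)cc2O[C@H](c2ccc(OCOC)cc2)C=1 | intermediate
15 | (2S)-3-{(2R)-2-[2-formyl-3,5-bis(methoxymethoxy)phenoxy]-1-hydroxy-2-[4-(methoxymethoxy)phenyl]ethyl}-7-(methoxymethoxy)-2-[4-(methoxymethoxy)phenyl]-2,3-dihydro-4H-chromen-4-one (epimers at C3 and the carbinol carbon) | O=C1c2ccc(OCOC)cc2O[C@H](c2ccc(OCOC)cc2)C1C(O)[C@H](Oc1cc(OCOC)cc(OCOC)c1C=O)c1ccc(OCOC)cc1 | intermediate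
16 | methanesulfonate of 15 at the carbinol oxygen (not isolated) | O=C1c2ccc(OCOC)cc2O[C@H](c2ccc(OCOC)cc2)C1C(OS(C)(=O)=O)[C@H](Oc1cc(OCOC)cc(OCOC)c1C=O)c1ccc(OCOC)cc1 | intermediate
17 | (2R,3E)-3-{(2S)-2-[2-formyl-3,5-bis(methoxymethoxy)phenoxy]-2-[4-(methoxymethoxy)phenyl]ethylidene}-7-(methoxymethoxy)-2-[4-(methoxymethoxy)phenyl]-2,3-dihydro-4H-chromen-4-one | O=C1c2ccc(OCOC)cc2O[C@H](c2ccc(OCOC)cc2)/C1=C\[C@H](Oc1cc(OCOC)cc(OCOC)c1C=O)c1ccc(OCOC)cc1 | intermediate
18 | ketyl radical of 17 with the formyl oxygen bound to SmI2 (not isolated) | O=C1c2ccc(OCOC)cc2O[C@H](c2ccc(OCOC)cc2)/C1=C\[C@H](Oc1cc(OCOC)cc(OCOC)c1[CH]O[Sm](I)I)c1ccc(OCOC)cc1 | intermediate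
19 | cyclised species with an O-SmI2 enolate at C4A and an O-SmI2 alkoxide at C4B (not isolated) | I[Sm](I)OC=1c2ccc(OCOC)cc2O[C@H](c2ccc(OCOC)cc2)C=1[C@H]1[C@H](O[Sm](I)I)c2c(OCOC)cc(OCOC)cc2O[C@@H]1c1ccc(OCOC)cc1 | intermediate
20 | (2S,3S)-3-[(2S,3S,4S)-4-hydroxy-5,7-bis(methoxymethoxy)-2-[4-(methoxymethoxy)phenyl]-3,4-dihydro-2H-chromen-3-yl]-7-(methoxymethoxy)-2-[4-(methoxymethoxy)phenyl]-2,3-dihydro-4H-chromen-4-one | O=C1c2ccc(OCOC)cc2O[C@H](c2ccc(OCOC)cc2)[C@@H]1[C@H]1[C@H](O)c2c(OCOC)cc(OCOC)cc2O[C@@H]1c1ccc(OCOC)cc1 | intermediate
21 | (2S,3S)-3-[(2S,3R)-5,7-bis(methoxymethoxy)-2-[4-(methoxymethoxy)phenyl]-4-oxo-3,4-dihydro-2H-chromen-3-yl]-7-(methoxymethoxy)-2-[4-(methoxymethoxy)phenyl]-2,3-dihydro-4H-chromen-4-one | O=C1c2ccc(OCOC)cc2O[C@H](c2ccc(OCOC)cc2)[C@@H]1[C@H]1C(=O)c2c(OCOC)cc(OCOC)cc2O[C@@H]1c1ccc(OCOC)cc1 | intermediate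
22 | (2S,3R)-3-[(2S,3R)-5,7-bis(methoxymethoxy)-2-[4-(methoxymethoxy)phenyl]-4-oxo-3,4-dihydro-2H-chromen-3-yl]-7-(methoxymethoxy)-2-[4-(methoxymethoxy)phenyl]-2,3-dihydro-4H-chromen-4-one | O=C1c2ccc(OCOC)cc2O[C@H](c2ccc(OCOC)cc2)[C@H]1[C@H]1C(=O)c2c(OCOC)cc(OCOC)cc2O[C@@H]1c1ccc(OCOC)cc1 | intermediate
23 | (2S,3R)-3-[(2S,3R)-5,7-dihydroxy-2-(4-hydroxyphenyl)-4-oxo-3,4-dihydro-2H-chromen-3-yl]-7-hydroxy-2-(4-hydroxyphenyl)-2,3-dihydro-4H-chromen-4-one | O=C1c2ccc(O)cc2O[C@H](c2ccc(O)cc2)[C@H]1[C@H]1C(=O)c2c(O)cc(O)cc2O[C@@H]1c1ccc(O)cc1 | target

## Step count and least certain steps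

Total: 14 steps. Longest linear sequence: 10 steps (from 9 through steps 5 to 14; the same length from 7 through steps 4 and 6 to 14).

Step 11 (key step). The most likely failure is reduction that starts at the aryl-ketone-conjugated enone instead of the electron-rich aldehyde, followed by a second electron transfer and beta-elimination of the aryloxide at C2B, that is reductive cleavage of the O1B–C2B bond before the ring can close. Pinacol coupling of the aldehyde and further reduction of the unit A ketone are lesser risks. Fallback: an intramolecular Stetter reaction sets out from 17. An N-heterocyclic carbene, generated from a triazolium salt such as 2-(pentafluorophenyl)-6,7-dihydro-5H-pyrrolo[2,1-c][1,2,4]triazolium tetrafluoroborate with i-Pr2NEt in toluene at rt, turns the formyl group into an acyl anion equivalent that adds to C3B. It forms the same C3B–C4B bond by the same 6-exo closure, but without electron transfer and hence without a reductive path to C–O cleavage, and it delivers the 1,4-diketone directly. The route is rejoined at 21 (any 22 formed alongside is the product of step 13 anyway), and step 12 becomes unnecessary. This fallback makes no compound outside the list (F0).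

Step 9. The most likely failure is proton transfer from the acidic C2B–H of 13 to the lithium enolate in competition with addition. This would cause loss of configuration at C2B and an intramolecular aldol of the resulting enolate onto the neighbouring aryl aldehyde (a Rap–Stoermer-type benzofuran closure). Ring opening of the flavanone enolate is a further risk if the temperature rises. Fallback: a Mukaiyama aldol addition sets out from 6, which is converted with LiN(SiMe3)2 and Me3SiCl in THF at −78 °C into (2S)-7-(methoxymethoxy)-2-[4-(methoxymethoxy)phenyl]-4-(trimethylsilyloxy)-2H-chromene F1. F1 and 13 are then combined with BF3·OEt2 in CH2Cl2 at −78 °C, where no basic species is present, and the route is rejoined at 15.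

Step 6. The most likely failure is partial loss of configuration through ionisation of the alkoxyphosphonium intermediate, whose benzylic cation is stabilised by the para-alkoxy group. Slow coupling of the ortho-disubstituted, internally hydrogen-bonded phenol would give that ionisation more time. Fallback: activation and displacement are separated, setting out from 10. MsCl and Et3N in CH2Cl2 at −20 °C give methoxymethyl (2S)-2-(methanesulfonyloxy)-2-[4-(methoxymethoxy)phenyl]acetate F2. F2 is displaced at 0 °C in MeCN by the preformed caesium phenoxide of 8 (from Cs2CO3), a stronger nucleophile at high concentration that favours direct SN2 inversion, and the route is rejoined at 11.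

Step 13. The most likely failure is expulsion of a ring aryloxide from the C3 enolates (retro-oxa-Michael ring opening), which on re-closure would scramble C2A or C2B; incomplete epimerisation is the lesser risk. Fallback: the base is omitted and the epimerisation is moved into the acidic deprotection, setting out from 21. Treatment with 3 M aq HCl in MeOH/THF at 55–60 °C first removes the acetals to give (2S,3S)-3-[(2S,3R)-5,7-dihydroxy-2-(4-hydroxyphenyl)-4-oxo-3,4-dihydro-2H-chromen-3-yl]-7-hydroxy-2-(4-hydroxyphenyl)-2,3-dihydro-4H-chromen-4-one F3. F3 then epimerises at C3A by acid-catalysed enolisation, which involves no enolate and hence no aryloxide expulsion, and the route is rejoined at 23.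

## Further compounds

F0 | step 11 | none | none
F1 | step 9 | (2S)-7-(methoxymethoxy)-2-[4-(methoxymethoxy)phenyl]-4-(trimethylsilyloxy)-2H-chromene | C[Si](C)(C)OC=1c2ccc(OCOC)cc2O[C@H](c2ccc(OCOC)cc2)C=1
F2 | step 6 | methoxymethyl (2S)-2-(methanesulfonyloxy)-2-[4-(methoxymethoxy)phenyl]acetate | COCOC(=O)[C@@H](OS(C)(=O)=O)c1ccc(OCOC)cc1
F3 | step 13 | (2S,3S)-3-[(2S,3R)-5,7-dihydroxy-2-(4-hydroxyphenyl)-4-oxo-3,4-dihydro-2H-chromen-3-yl]-7-hydroxy-2-(4-hydroxyphenyl)-2,3-dihydro-4H-chromen-4-one | O=C1c2ccc(O)cc2O[C@H](c2ccc(O)cc2)[C@@H]1[C@H]1C(=O)c2c(O)cc(O)cc2O[C@@H]1c1ccc(O)cc1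
A1 | alternative 1 | acylphloroglucinol with open unit B pyranone and C2B tert-butyldimethylsilyl ether, attached at C3A of bis-O-methoxymethyl unit A | O=C1c2ccc(OCOC)cc2O[C@H](c2ccc(OCOC)cc2)[C@H]1[C@@H](C(=O)c1c(O)cc(O)cc1O)[C@@H](O[Si](C)(C)C(C)(C)C)c1ccc(OCOC)cc1
A2 | alternative 1 | 6-(2-oxoalkyl)-4-hydroxy-2H-pyran-2-one precursor of A1 (pyranone in place of the trihydroxyphenyl ring) | O=C1c2ccc(OCOC)cc2O[C@H](c2ccc(OCOC)cc2)[C@H]1[C@@H](C(=O)Cc1cc(O)cc(=O)o1)[C@@H](O[Si](C)(C)C(C)(C)C)c1ccc(OCOC)cc1
A3 | alternative 2 | 23 with methoxymethyl ethers at O7A, O5B and O7B and free 4'-hydroxyls | O=C1c2ccc(OCOC)cc2O[C@H](c2ccc(O)cc2)[C@H]1[C@H]1C(=O)c2c(OCOC)cc(OCOC)cc2O[C@@H]1c1ccc(O)cc1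
A4 | alternative 2 | 2,3-bis(4-hydroxybenzyl)-1-[2-hydroxy-4-(methoxymethoxy)phenyl]-4-[2-hydroxy-4,6-bis(methoxymethoxy)phenyl]butane-1,4-dione with the C3A and C3B configuration of 23 | O=C(c1ccc(OCOC)cc1O)[C@@H](Cc1ccc(O)cc1)[C@H](Cc1ccc(O)cc1)C(=O)c1c(O)cc(OCOC)cc1OCOC
A5 | alternative 3 | 23 with free O7A hydroxyl and methoxymethyl ethers at O4'A, O5B, O7B and O4'B | O=C1c2ccc(O)cc2O[C@H](c2ccc(OCOC)cc2)[C@H]1[C@H]1C(=O)c2c(OCOC)cc(OCOC)cc2O[C@@H]1c1ccc(OCOC)cc1
A6 | alternative 3 | 5-bromo-2-[4-(methoxymethoxy)phenyl]-2,3-dihydro-4H-pyran-4-one carrying the tris-O-methoxymethyl unit B flavanone at C3 | O=C1C(Br)=CO[C@H](c2ccc(OCOC)cc2)[C@H]1[C@H]1C(=O)c2c(OCOC)cc(OCOC)cc2O[C@@H]1c1ccc(OCOC)cc1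
A7 | alternative 3 | (E)-1-methoxy-3-(trimethylsilyloxy)buta-1,3-diene | CO/C=C/C(=C)O[Si](C)(C)C
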